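**Retrosynthetic overview**
Ring numbering: C1 carbonyl, C2=C3, C4 CHOH, C5 C(OH)(chain), C6 CH2. A late redox exchange (C4 ketone to alcohol, C1 carbinol to ketone) leads back to a 4-silyloxy-6-alkyl-6-hydroxycyclohex-2-enone, an acyloin whose carbonyl is C4.
Enabling feature: in the ring C1–C6, the oxygen-bearing neighbours C4 and C5 form an α-ketol retron, because C5 is a fully substituted carbinol bonded to the ring methylene C6. Returning C6 from C5 to C4 contracts the ring to the cyclopentene C1–C2–C3–C4–C6, with C5 as an exocyclic acyl carbon.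
This 1-acylcyclopent-2-enol comes from commercial (R)-4-silyloxycyclopent-2-enone by acetyl-anion addition, then alkylation of the methyl ketone with a C18 iodide (bought E-hexenyl unit plus a C12 dibromide).
Ring order: the only ring is bought five-membered and enlarged to six members in the key step, a single isomerisation that delivers the ring, the quaternary carbinol and the enone. Chirality is relayed C1 → C4 → C5 → C4, and the C1 stereocentre is erased by the last oxidation.

Key step: step 6

Assumption: the target SMILES is read as the (4S,5S) trans-diol bearing an (E)-nonadec-16-en-1-yl chain on C5. The ring numbering above is kept for all precursors.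

Step 1
Reactants: 1 (E)-hex-3-en-1-ol
Product: 2 (E)-1-bromohex-3-ene
Conditions: CBr4, PPh3, CH2Cl2, 0 °C
Reagents that add atoms: carbon tetrabromide, BrC(Br)(Br)Br
Why: Appel reaction, in which the alkoxyphosphonium salt of the primary alcohol is displaced by bromide in an SN2 step under neutral conditions that leave the E-alkene untouched.

Step 2
Reactants: 2 (E)-1-bromohex-3-ene; 3 1,12-dibromododecane
Product: 5 (E)-18-bromooctadec-3-ene, via hexenylmagnesium bromide 4 (not isolated)
Conditions: Mg, THF, 25 °C; then 3 (3 equiv), Li2CuCl4 (cat.), THF, −10 to 0 °C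
Reagents that add atoms: none
Why: Li2CuCl4-catalysed cross-coupling of a primary alkyl Grignard reagent with a primary alkyl bromide, a standard sp3–sp3 chain extension in which excess dibromide favours single substitution and the alkene keeps its E geometry.

Step 3
Reactants: 5 (E)-18-bromooctadec-3-ene
Product: 6 (E)-18-iodooctadec-3-ene
Conditions: NaI, acetone, reflux
Reagents that add atoms: sodium iodide, [Na+].[I-]
Why: Finkelstein reaction, in which precipitation of NaBr from acetone drives the halide exchange and gives the more reactive alkylating agent for step 5.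

Step 4
Reactants: 7 ethyl vinyl ether; 8 (R)-4-(tert-butyldimethylsilyloxy)cyclopent-2-en-1-one
Product: 11 1-[(1S,4R)-4-(tert-butyldimethylsilyloxy)-1-hydroxycyclopent-2-en-1-yl]ethan-1-one, via 1-ethoxyvinyllithium 9 (not isolated), via ethoxyvinyl carbinol 10 (not isolated)
Conditions: 7, t-BuLi, THF, −78 to 0 °C; 8, −78 °C; then 1 M HCl, THF, 0 °C
Reagents that add atoms: water, O
Why: α-Lithiated ethyl vinyl ether is an acetyl anion equivalent that adds 1,2 to the enone from the face opposite the silyloxy group, which sets the tertiary carbinol C4 as 1S (any minor epimer is removed by chromatography), and brief aqueous acid hydrolyses only the acyclic enol ether to the methyl ketone.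

Step 5
Reactants: 11 1-[(1S,4R)-4-(tert-butyldimethylsilyloxy)-1-hydroxycyclopent-2-en-1-yl]ethan-1-one; 6 (E)-18-iodooctadec-3-ene
Product: 13 (E)-1-[(1S,4R)-4-(tert-butyldimethylsilyloxy)-1-hydroxycyclopent-2-en-1-yl]icos-17-en-1-one, via dilithium enolate alkoxide 12 (not isolated)
Conditions: LiN(i-Pr)2 (2.2 equiv), THF, −78 °C; 6, DMPU, −78 to 0 °C
Reagents that add atoms: none
Why: Kinetic enolate alkylation of an α-hydroxy methyl ketone through its alkoxide–enolate dianion, where the methyl group is the only enolisable position, the primary iodide reacts by SN2, and no stereocentre is touched.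

Step 6
Reactants: 13 (E)-1-[(1S,4R)-4-(tert-butyldimethylsilyloxy)-1-hydroxycyclopent-2-en-1-yl]icos-17-en-1-one
Product: 14 (4R,6S)-4-(tert-butyldimethylsilyloxy)-6-hydroxy-6-[(E)-nonadec-16-en-1-yl]cyclohex-2-en-1-one
Conditions: Al(Ot-Bu)3 (1.2 equiv), toluene, 90 °C
Reagents that add atoms: none
Why: Al(Ot-Bu)3 exchanges with the tertiary OH of 13 and binds the acyl oxygen, so O–C4–C5=O is held syn-periplanar in a five-membered aluminium chelate with the two ring carbons on C4 on opposite faces of the acyl plane, and a suprafacial 1,2-shift of C6 from C4 to C5 turns C4 into the ketone and C5 into the carbinol (α-ketol, or acyloin, rearrangement). The closest known reaction type is the Lewis-acid- or base-mediated enlargement of 1-acylcyclopentanols to 2-alkyl-2-hydroxycyclohexanones, best known as the D-homoannulation of 17-hydroxy-20-oxo steroids. The six-membered ring is closed not by an exo or endo cyclisation but by this three-centre shift, which inserts C5 between C4 and C6 of the cyclopentene. The one new stereocentre, C5, is controlled by the C4 configuration of 13, because within the chelate C6 can reach only one face of the acyl carbon, giving 5S (6S in the numbering of 14) while C4 loses its stereogenicity. The step needs group selectivity for C6 over the alkenyl carbon C3: every shift is reversible here, and only migration of C6 leaves the new C4 carbonyl conjugated with C2=C3 in a less strained cyclohexenone, so 14 should be the thermodynamic sink and the unconjugated C3-shift isomer should drain back through 13. The tert-butoxide ligands carry no transferable hydride, so no Meerwein–Ponndorf–Verley reduction competes, and the silyl ether and the chain alkene are inert.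

Step 7
Reactants: 14 (4R,6S)-4-(tert-butyldimethylsilyloxy)-6-hydroxy-6-[(E)-nonadec-16-en-1-yl]cyclohex-2-en-1-one
Product: 15 (1S,2S,5R)-5-(tert-butyldimethylsilyloxy)-1-[(E)-nonadec-16-en-1-yl]cyclohex-3-ene-1,2-diol
Conditions: Zn(BH4)2, Et2O, −30 °C
Reagents that add atoms: none
Why: Chelation-controlled (Cram chelate) 1,2-reduction, in which zinc ties the C5 hydroxyl to the C4 carbonyl, the alkyl chain becomes axial, and hydride enters from the opposite face to give the 4S alcohol trans to the C5 hydroxyl.

Step 8
Reactants: 15 (1S,2S,5R)-5-(tert-butyldimethylsilyloxy)-1-[(E)-nonadec-16-en-1-yl]cyclohex-3-ene-1,2-diol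
Product: 16 (1S,2S,4R)-2-[(E)-nonadec-16-en-1-yl]cyclohex-5-ene-1,2,4-triol
Conditions: HF·pyridine, pyridine, THF, 0 °C to rt
Reagents that add atoms: none
Why: Fluoride-mediated silyl ether cleavage driven by the strong Si–F bond, with the buffered reagent sparing the allylic alcohols and both alkenes.

Step 9
Reactants: 16 (1S,2S,4R)-2-[(E)-nonadec-16-en-1-yl]cyclohex-5-ene-1,2,4-triol
Product: 17 (4S,5S)-4,5-dihydroxy-5-[(E)-nonadec-16-en-1-yl]cyclohex-2-en-1-one
Conditions: activated MnO2, CH2Cl2, rt
Reagents that add atoms: none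
Why: MnO2 oxidation of an allylic alcohol, in which the C1 carbinol next to a CH2 group is far more accessible to the solid oxidant than the C4 carbinol next to the fully substituted C5, the tertiary alcohol and the isolated alkene are inert, and the neutral medium avoids dehydration of the β-hydroxy ketone.

**Compound list**
1 | (E)-hex-3-en-1-ol | CC/C=C/CCO | starting material
2 | (E)-1-bromohex-3-ene | CC/C=C/CCBr | intermediate
3 | 1,12-dibromododecane | BrCCCCCCCCCCCCBr | starting material
4 | (E)-hex-3-en-1-ylmagnesium bromide | CC/C=C/CC[Mg]Br | intermediate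
5 | (E)-18-bromooctadec-3-ene | CC/C=C/CCCCCCCCCCCCCCBr | intermediate
6 | (E)-18-iodooctadec-3-ene | CC/C=C/CCCCCCCCCCCCCCI | intermediate
7 | ethyl vinyl ether | C=COCC | starting material
8 | (R)-4-(tert-butyldimethylsilyloxy)cyclopent-2-en-1-one | O=C1C=C[C@H](O[Si](C)(C)C(C)(C)C)C1 | starting material
9 | 1-ethoxyvinyllithium | [Li]C(=C)OCC | intermediate
10 | (1S,4R)-4-(tert-butyldimethylsilyloxy)-1-(1-ethoxyvinyl)cyclopent-2-en-1-ol | C=C(OCC)[C@@]1(O)C=C[C@H](O[Si](C)(C)C(C)(C)C)C1 | intermediate
11 | 1-[(1S,4R)-4-(tert-butyldimethylsilyloxy)-1-hydroxycyclopent-2-en-1-yl]ethan-1-one | CC(=O)[C@@]1(O)C=C[C@H](O[Si](C)(C)C(C)(C)C)C1 | intermediate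
12 | dilithium enolate alkoxide of 11 | [Li+].[Li+].C=C([O-])[C@@]1([O-])C=C[C@H](O[Si](C)(C)C(C)(C)C)C1 | intermediate
13 | (E)-1-[(1S,4R)-4-(tert-butyldimethylsilyloxy)-1-hydroxycyclopent-2-en-1-yl]icos-17-en-1-one | CC/C=C/CCCCCCCCCCCCCCCC(=O)[C@@]1(O)C=C[C@H](O[Si](C)(C)C(C)(C)C)C1 | intermediate
14 | (4R,6S)-4-(tert-butyldimethylsilyloxy)-6-hydroxy-6-[(E)-nonadec-16-en-1-yl]cyclohex-2-en-1-one | CC/C=C/CCCCCCCCCCCCCCC[C@]1(O)C[C@@H](O[Si](C)(C)C(C)(C)C)C=CC1=O | intermediate
15 | (1S,2S,5R)-5-(tert-butyldimethylsilyloxy)-1-[(E)-nonadec-16-en-1-yl]cyclohex-3-ene-1,2-diol | CC/C=C/CCCCCCCCCCCCCCC[C@]1(O)C[C@@H](O[Si](C)(C)C(C)(C)C)C=C[C@@H]1O | intermediate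
16 | (1S,2S,4R)-2-[(E)-nonadec-16-en-1-yl]cyclohex-5-ene-1,2,4-triol | CC/C=C/CCCCCCCCCCCCCCC[C@]1(O)C[C@@H](O)C=C[C@@H]1O | intermediate
17 | (4S,5S)-4,5-dihydroxy-5-[(E)-nonadec-16-en-1-yl]cyclohex-2-en-1-one | CC/C=C/CCCCCCCCCCCCCCC[C@]1(O)CC(=O)C=C[C@@H]1O | target

Total step count: 9. Longest linear sequence: 8 steps (1, 2, 3, 5, 6, 7, 8, 9).

**Steps most likely to fail**

Step 6. The alkenyl carbon C3 may shift faster than C6, and equilibration to the conjugated enone may be too slow to outrun loss of silanol at 90 °C.
- The fallback sets out from 13 and masks the competing alkene.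
- Hydroxyl-directed epoxidation with VO(acac)2 and t-BuOOH acts only on the ring alkene next to the tertiary alcohol and gives the epoxy ketol F1.
- In F1, C3 is an oxygen-bearing sp3 carbon of poor migratory aptitude. The same α-ketol ring enlargement can therefore move only C6, giving the epoxy ketone F2.
- Reductive removal of the α,β-epoxide oxygen with Zn, NaI and AcOH restores C2=C3, and the route is rejoined at 14.

Step 9. Site selectivity may be poor: oxidation at C4, or at both carbinols, would be followed by dehydration to quinoid material.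
- The fallback sets out from 15, while C1 is still silylated.
- 2-Methoxypropene and pyridinium tosylate tie C4–OH and C5–OH together as the trans-fused acetonide F3.
- Bu4NF frees the C1 carbinol to give the acetonide alcohol F4.
- Dess–Martin periodinane gives the acetonide enone F5.
- Aqueous acetic acid removes the strained acetal, and the route is rejoined at 17.

Step 5. Proton exchange between product and dianion, together with a slow SN2 step, may lead to incomplete or multiple alkylation.
- The fallback sets out from 11, which is condensed with Me2NNH2 to the dimethylhydrazone F6.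
- Double deprotonation with LiN(i-Pr)2 and alkylation of the more nucleophilic azaenolate with 6 gives the chain-extended hydrazone F7.
- Hydrolysis with Cu(OAc)2 in aqueous THF rejoins the route at 13.

**Further compounds**
F1 | step 6 | epoxy ketol: 13 with C2–C3 as an oxirane on the face of the C4 hydroxyl | CC/C=C/CCCCCCCCCCCCCCCC(=O)[C@@]1(O)[C@@H]2O[C@@H]2[C@H](O[Si](C)(C)C(C)(C)C)C1
F2 | step 6 | epoxy ketone: 14 with C2–C3 as an oxirane | CC/C=C/CCCCCCCCCCCCCCC[C@]1(O)C[C@@H](O[Si](C)(C)C(C)(C)C)[C@H]2O[C@H]2C1=O
F3 | step 9 | C4,C5-acetonide of 15 | CC/C=C/CCCCCCCCCCCCCCC[C@]12C[C@@H](O[Si](C)(C)C(C)(C)C)C=C[C@@H]1OC(C)(C)O2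
F4 | step 9 | C4,C5-acetonide of 16 (free C1 carbinol) | CC/C=C/CCCCCCCCCCCCCCC[C@]12C[C@@H](O)C=C[C@@H]1OC(C)(C)O2
F5 | step 9 | C4,C5-acetonide of 17 | CC/C=C/CCCCCCCCCCCCCCC[C@]12CC(=O)C=C[C@@H]1OC(C)(C)O2
F6 | step 5 | N,N-dimethylhydrazone of 11 | C/C(=N\N(C)C)[C@@]1(O)C=C[C@H](O[Si](C)(C)C(C)(C)C)C1
F7 | step 5 | N,N-dimethylhydrazone of 13 | CC/C=C/CCCCCCCCCCCCCCC/C(=N\N(C)C)[C@@]1(O)C=C[C@H](O[Si](C)(C)C(C)(C)C)C1
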